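## The problem

The target **26** is a flavonol 3‑methyl ether: a 4H‑chromen‑4‑one (rings A and C) with an aryl ring B on C2. It has no stereocentre, so the task is one of regiochemistry and of telling seven oxygen substituents apart. Ring A is substituted everywhere except C6 (5‑OH, 7‑OMe, 8‑OMe, O1 on C8a, the carbonyl carbon C4 on C4a). Ring C carries the 3‑methoxyl, and ring B has free hydroxyls at C2' and C4' and a methoxyl at C5'. Three oxygens must end as free hydroxyls and four as methyl ethers. Ring B therefore needs removable protection, and the 5‑oxygen can be singled out because it is hydrogen‑bonded to the C4 carbonyl: a 5‑methoxyl is the one methyl ether that a chelating Lewis acid removes, and a free 5‑hydroxyl resists alkylation. The sensitive features are the 5,8‑dioxygenated ring A and the 2',4',5'‑trioxygenated ring B (both oxidise easily once free), benzyl ethers toward strong Lewis acids, and enol ether intermediates toward aqueous acid. The key step rests on the fact that O1 (on C8a) and C4 (on C4a) are ortho neighbours on ring A and that C4a has the C5 oxygen on its other side. An aryne across C4a–C8a with a methoxyl at C5 is polarised so that an oxygen nucleophile adds at C8a and the carbanion, and hence the acyl group, ends at C4a. A C8 oxygen on that aryne would cancel the bias, so it has to be introduced afterwards, para to the 5‑hydroxyl.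

## Retrosynthesis

**26 from 25.** The two O–benzyl bonds on ring B are cut last. Benzyl is chosen because hydrogenolysis touches neither the methyl ethers nor the chelated 5‑hydroxyl, and because benzyl ethers should tolerate fluoride at high temperature, aqueous alkali and a moderated Lewis acid. The forward step only asks that the tetrasubstituted C2=C3 bond of the chromone is not reduced.

**25 from 22 (C8–O bond).** The 8‑methoxyl is traced back through hydroquinone **24** and aryl sulfate **23** to the 5‑hydroxyflavone **22**. The forward reaction is a para‑hydroxylation of the phenoxide with persulfate, followed by methylation of the only non‑chelated hydroxyl. Placing this oxidation late keeps ring A simple and symmetric in the early intermediates; the price is one step of modest efficiency.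

**22 from 21 (O–methyl bond at C5).** The 5‑hydroxyl is revealed from the trimethyl ether **21** by chelation‑controlled demethylation. This lets ring A enter as a symmetric 3,5‑dimethoxy unit with no separate protecting group for O5. The forward step must distinguish the 5‑methoxyl from the 3‑methoxyl and from the benzyl ethers.

**21 from 7 and 18 (key disconnection).** Three bonds are cut at once: O1–C8a, C4–C4a and O1–C2. This leads to the ortho‑silylaryl triflate **7** and the β‑methoxyacrylic acid **18**. In the forward direction, aryne **19** inserts into the O–acyl bond of **18** to give the ortho‑acylphenoxide **20**, which closes ring C by displacing the β‑methoxyl. A classical acylation of a phloroglucinol ketone followed by rearrangement and cyclodehydration would form the same bonds in three or four operations; the aryne cascade forms them in one and joins two fragments of similar size. The forward reaction has to capture the aryne regioselectively, transfer the acyl group faster than the aryl anion is protonated, and close the ring.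

**18 from 13 and 14.** Acid **18** comes from ester **17**, which is the O‑methyl enol ether of β‑ketoester **16**. Ketoester **16** is the oxidation product of aldol **15**, and the aldol cut (the future C2–C3 bond) gives aldehyde **13** and methyl methoxyacetate **14**. The aldol–oxidation pair is preferred to a crossed Claisen condensation because an electron‑rich, ortho‑substituted benzoate is a poor acyl acceptor. The stereocentres of **15** do not matter because both are removed.

**13 from 8.** The formyl group of **13** is removed to give the trialkoxybenzene **11**, whose most nucleophilic position is the required one. Ether **11** comes from phenol **10**, which arises from commercial 3‑(benzyloxy)‑4‑methoxybenzaldehyde **8** by exchange of the formyl group for a hydroxyl via formate **9**. The sequence converts the 3,4‑dioxygenated pattern of **8** into the 2,4,5‑pattern of ring B using only standard reactions.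

**7 from 1.** The silyl and triflate groups of **7** are traced to the carbamate **5** and on to the carbamate **2** of 3,5‑dimethoxyphenol **1**. The carbamate directs metalation to the carbon between itself and a methoxyl, which fixes the regiochemistry that a direct halogenation of **1** would leave in doubt.

## Roads not taken

**Alternative 1:** The cut is at C4a–C4 and C4–C3, with carbon monoxide supplying C4. The aryl iodide 1‑(benzyloxy)‑2‑iodo‑4,5‑dimethoxy‑3‑(methoxymethoxy)benzene **A2**, carbon monoxide and the enolate of the ring B ketone **A3** would be coupled under zerovalent palladium (Pd(dba)2 with Xantphos) to give the 1,3‑diketone **A1**. Acid would then remove the acetal and cyclodehydrate, and hydrogenolysis of three benzyl ethers would finish.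
- Merits: all ring A oxygens, including the one at C8, are present from the start. No late C–H oxidation and no selective demethylation are needed, and the end game is two steps. In this respect the road is better than the chosen plan.
- Weak points: **A2** is a pentasubstituted benzene with four differently protected oxygens and an iodine between two ortho alkoxy groups, so its preparation is much longer than that of **7**. Carbonylative ketone arylation is established mainly for unhindered aryl halides; here a doubly ortho‑substituted acylpalladium must be intercepted by a hindered α‑methoxy enolate, with direct arylation without carbon monoxide and O‑acylation as competitors. The key step closes no ring.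
- Against its shorter end game the chosen plan sets a three‑step symmetric ring A donor, a key step that forms three bonds and ring C at the final oxidation level, and no pressurised toxic gas.

**Alternative 2:** The cut is at C1'–C2' and C5'–C6', so ring B is built last. The alkyne 2‑ethynyl‑3,5,7,8‑tetramethoxychromone **A5** would undergo Diels–Alder addition with the diene 1,4‑dimethoxy‑1,3‑bis(trimethylsilyloxy)buta‑1,3‑diene **A6**. Acid work‑up with loss of methanol and the silyl groups would give the diphenol **A4**, and one chelation‑controlled 5‑O‑demethylation would complete the synthesis.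
- Merits: the ring B hydroxyls appear unprotected, so there are no benzyl ethers and no hydrogenolysis. The C8 oxygen is built in, and only one step follows the key step. These are real advantages in protecting‑group economy.
- Weak points: **A5** already contains the whole of rings A and C with four methoxyls, so the hard part of the molecule is only moved into a long linear preparation of the dienophile. Its alkyne is activated only vinylogously through the chromone and is deactivated by the 3‑methoxyl. The diene **A6** is hydrolytically fragile, and conjugate addition without ring closure can compete with cycloaddition. Aromatisation must lose methanol and not the silyloxy group.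
- The chosen plan offers convergence from two simple fragments and a key step with close precedent, against the extra protecting‑group steps it needs.

**Alternative 3:** The cut is at C3–C4. The dialdehyde **A8** would be closed by an N‑heterocyclic carbene (triazolium salt with an amine base) in an intramolecular benzoin reaction to the racemic trans ketol **A7**. Dehydrogenation to the flavonol, 3‑O‑methylation and hydrogenolysis would follow.
- Merits: the conditions are mild and metal‑free. All oxygens are in place early, and the 5‑benzyloxy group becomes the free 5‑hydroxyl on hydrogenolysis, so neither the persulfate oxidation nor the selective demethylation is needed. The end game is therefore cleaner than in the chosen plan.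
- Weak points: **A8** contains an α‑aryl‑α‑aryloxy acetaldehyde, which is enolisable and labile. It is awkward to make, since a hindered, hydrogen‑bonded salicylaldehyde must be O‑alkylated with a secondary benzylic electrophile. The carbene must add to the doubly ortho‑substituted, electron‑rich aromatic aldehyde and not to the aliphatic one; otherwise the isomeric ketol results. Two stereocentres are created only to be erased, and the oxidation level must be adjusted afterwards.
- The chosen plan sets against this stable, easily made precursors and direct arrival at the chromone.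

Key step: step 11

Assumption: enol ether **17** and acid **18** are drawn as the Z isomers (β‑methoxyl trans to the carboxyl group), the expected outcome of O‑alkylation of a free enolate. The geometry is lost in the ring closure of step 11, so either isomer or a mixture would serve.

## Route

Step 1
Reactants: 1 3,5-dimethoxyphenol
Product: 2 3,5-dimethoxyphenyl N-isopropylcarbamate
Conditions: i-PrNCO, Et3N (cat.), CH2Cl2, rt
Reagents that add atoms: isopropyl isocyanate, CC(C)N=C=O
Why: Base-catalysed addition of the phenol to the isocyanate (carbamoylation); the N-isopropyl carbamate is a strong ortho-directing group that can later be removed under mild amine conditions.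

Step 2
Reactants: 2 3,5-dimethoxyphenyl N-isopropylcarbamate
Product: 5 3,5-dimethoxy-2-(trimethylsilyl)phenyl N-isopropylcarbamate, via N-silyl carbamate 3 (not isolated), via N,C-disilyl carbamate 4 (not isolated)
Conditions: TMSOTf, TMEDA, Et2O, 0 °C → rt; n-BuLi, TMEDA, −78 °C; TMSCl, −78 °C → rt; aq. NaHSO4
Reagents that add atoms: chlorotrimethylsilane, C[Si](C)(C)Cl
Why: Directed ortho-metalation: after in situ N-silylation the carbamate directs n-BuLi to C2, which is flanked by the carbamate and a methoxyl and should be favoured over C4 between the two weaker methoxyl directors. TMSCl traps the aryllithium and the acidic work-up removes the N-silyl group of 4.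

Step 3
Reactants: 5 3,5-dimethoxy-2-(trimethylsilyl)phenyl N-isopropylcarbamate
Product: 7 3,5-dimethoxy-2-(trimethylsilyl)phenyl trifluoromethanesulfonate, via silyl phenol 6 (not isolated)
Conditions: DBU, Et2NH, MeCN, 40 °C; then PhNTf2, rt
Reagents that add atoms: N-phenylbis(trifluoromethanesulfonimide), O=S(=O)(N(c1ccccc1)S(=O)(=O)C(F)(F)F)C(F)(F)F
Why: DBU deprotonates the carbamate N–H and isopropyl isocyanate is expelled and scavenged by diethylamine as a urea; the phenoxide of 6 is triflated in the same flask, a standard one-pot entry to ortho-silylaryl triflates.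

Step 4
Reactants: 8 3-(benzyloxy)-4-methoxybenzaldehyde
Product: 10 3-(benzyloxy)-4-methoxyphenol, via aryl formate 9 (not isolated)
Conditions: mCPBA, CH2Cl2, rt; then K2CO3 (cat.), MeOH, rt
Reagents that add atoms: 3-chloroperoxybenzoic acid, OOC(=O)c1cccc(Cl)c1
Why: Baeyer–Villiger (Dakin-type) oxidation: the electron-rich aryl group migrates in the peracid adduct to give formate 9, which is methanolysed to the phenol.

Step 5
Reactants: 10 3-(benzyloxy)-4-methoxyphenol
Product: 11 2,4-bis(benzyloxy)-1-methoxybenzene
Conditions: BnBr, K2CO3, DMF, rt
Reagents that add atoms: benzyl bromide, BrCc1ccccc1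
Why: Williamson ether synthesis on a phenoxide.

Step 6
Reactants: 11 2,4-bis(benzyloxy)-1-methoxybenzene
Product: 13 2,4-bis(benzyloxy)-5-methoxybenzaldehyde, via iminium salt 12 (not isolated)
Conditions: POCl3, DMF, 0 → 60 °C; then aq. NaOAc
Reagents that add atoms: N,N-dimethylformamide, CN(C)C=O; water, O
Why: Vilsmeier–Haack formylation: C5 of 11 is para to one benzyloxy group and ortho to the other, the position attacked in 1,2,4-trialkoxybenzenes. C3 lies between two benzyloxy groups and C6 is activated by one oxygen only.

Step 7
Reactants: 13 2,4-bis(benzyloxy)-5-methoxybenzaldehyde; 14 methyl methoxyacetate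
Product: 15 methyl 3-[2,4-bis(benzyloxy)-5-methoxyphenyl]-3-hydroxy-2-methoxypropanoate (racemic mixture of diastereomers)
Conditions: LiN(i-Pr)2, THF, −78 °C; then 13; aq. NH4Cl
Reagents that add atoms: none
Why: Aldol addition of the lithium ester enolate to a non-enolisable aldehyde; both new stereocentres are removed in steps 8 and 9, so the mixture is carried on as such.

Step 8
Reactants: 15 methyl 3-[2,4-bis(benzyloxy)-5-methoxyphenyl]-3-hydroxy-2-methoxypropanoate
Product: 16 methyl 3-[2,4-bis(benzyloxy)-5-methoxyphenyl]-2-methoxy-3-oxopropanoate (racemic)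
Conditions: Dess–Martin periodinane, NaHCO3, CH2Cl2, 0 °C → rt
Reagents that add atoms: none
Why: Dess–Martin oxidation of a secondary benzylic alcohol to the ketone; buffering and near-stoichiometric oxidant limit further oxidation at the α-carbon.

Step 9
Reactants: 16 methyl 3-[2,4-bis(benzyloxy)-5-methoxyphenyl]-2-methoxy-3-oxopropanoate
Product: 17 methyl (Z)-3-[2,4-bis(benzyloxy)-5-methoxyphenyl]-2,3-dimethoxyprop-2-enoate
Conditions: Cs2CO3, Me2SO4, DMF, 0 °C → rt
Reagents that add atoms: dimethyl sulfate, COS(=O)(=O)OC
Why: O-alkylation of a β-ketoester enolate: a loosely paired cesium enolate in DMF and a hard sulfate electrophile favour attack through oxygen, and the α-carbon is tertiary and crowded, which disfavours C-methylation. The extended enolate should place the new methoxyl trans to the ester.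

Step 10
Reactants: 17 methyl (Z)-3-[2,4-bis(benzyloxy)-5-methoxyphenyl]-2,3-dimethoxyprop-2-enoate
Product: 18 (Z)-3-[2,4-bis(benzyloxy)-5-methoxyphenyl]-2,3-dimethoxyprop-2-enoic acid
Conditions: LiOH·H2O, THF/MeOH/H2O, 50 °C; then 1 M HCl to pH 4, 0 °C
Reagents that add atoms: lithium hydroxide, [Li+].[OH-]
Why: Ester saponification by acyl substitution; the fully substituted, donor-bearing β-carbon resists conjugate attack by hydroxide, and cold, mild acidification spares the enol ether.

Step 11
Reactants: 7 3,5-dimethoxy-2-(trimethylsilyl)phenyl trifluoromethanesulfonate; 18 (Z)-3-[2,4-bis(benzyloxy)-5-methoxyphenyl]-2,3-dimethoxyprop-2-enoic acid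
Product: 21 2-[2,4-bis(benzyloxy)-5-methoxyphenyl]-3,5,7-trimethoxy-4H-chromen-4-one, via 3,5-dimethoxybenzyne 19 (not isolated), via ortho-hydroxyaryl enone 20 (not isolated)
Conditions: 7 (1.5 equiv), CsF (4 equiv), THF, 125 °C (sealed tube)
Reagents that add atoms: none
Why: Fluoride removes the silyl group of 7 and triflate leaves, giving aryne 19, whose triple bond is polarised by the inductively withdrawing methoxyl beside it so that the carbon remote from that methoxyl (the future C8a) is the electrophilic end. The cesium carboxylate of 18 adds there through oxygen, which places the aryl anion at the future C4a, between the ester oxygen and the methoxyl. The anion attacks the neighbouring ester carbonyl through a four-membered transition state (4-exo-trig) and the strained adduct opens to the ortho-acylphenoxide 20, a net insertion of the aryne into the O–acyl bond that forms O1–C8a and C4–C4a. The phenoxide then adds to the β-carbon of the enone (6-endo-trig oxa-Michael addition) and methoxide is expelled, which forms O1–C2 and closes ring C directly at the chromone oxidation level; no stereocentre is created and the alkene geometry of 18 is lost in the tetrahedral intermediate. The closest known reaction type is the fluoride-promoted insertion of arynes into the O–acyl bond of carboxylic acids, which gives ortho-hydroxyaryl ketones and, with unsaturated acids, chroman-4-ones and flavones through the same phenoxide conjugate addition. The step needs regioselective capture of the unsymmetrical aryne, which the C5 methoxyl secures (the other methoxyl is meta to the attacked carbon and does not oppose it), and acyl transfer faster than protonation of the aryl anion, which an aprotic medium at high temperature with the acid as the only proton source should secure. Attack of the aryl anion on the β-carbon, which would lead to an isomeric coumarin, is disfavoured because it needs the less stable ester conformer and a fully substituted, donor-bearing carbon.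

Step 12
Reactants: 21 2-[2,4-bis(benzyloxy)-5-methoxyphenyl]-3,5,7-trimethoxy-4H-chromen-4-one
Product: 22 2-[2,4-bis(benzyloxy)-5-methoxyphenyl]-5-hydroxy-3,7-dimethoxy-4H-chromen-4-one
Conditions: AlCl3, MeCN, rt → 50 °C; then dil. HCl
Reagents that add atoms: none
Why: Chelation-controlled demethylation: aluminium binds the C4 carbonyl and the peri 5-methoxyl oxygen in a six-membered chelate and chloride removes the methyl group by SN2. The 3-methoxyl can only form a five-membered chelate, and unchelated methyl and benzyl ethers are not activated by the acetonitrile-moderated Lewis acid.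

Step 13
Reactants: 22 2-[2,4-bis(benzyloxy)-5-methoxyphenyl]-5-hydroxy-3,7-dimethoxy-4H-chromen-4-one
Product: 24 2-[2,4-bis(benzyloxy)-5-methoxyphenyl]-5,8-dihydroxy-3,7-dimethoxy-4H-chromen-4-one, via aryl sulfate 23 (not isolated)
Conditions: K2S2O8, aq. KOH, pyridine, 0 °C → rt; then 2 M HCl, Na2SO3 (cat.), aq. dioxane, 80 °C
Reagents that add atoms: potassium peroxodisulfate, [K+].[K+].[O-]S(=O)(=O)OOS(=O)(=O)[O-]
Why: Elbs persulfate oxidation: the phenoxide of the 5-hydroxyl attacks the peroxide oxygen through its para carbon C8 to give aryl sulfate 23, which dilute acid hydrolyses; this is the classical way from 5-hydroxy-7-methoxyflavones to their 5,8-dihydroxy derivatives.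

Step 14
Reactants: 24 2-[2,4-bis(benzyloxy)-5-methoxyphenyl]-5,8-dihydroxy-3,7-dimethoxy-4H-chromen-4-one
Product: 25 2-[2,4-bis(benzyloxy)-5-methoxyphenyl]-5-hydroxy-3,7,8-trimethoxy-4H-chromen-4-one
Conditions: Me2SO4 (1.05 equiv), K2CO3, acetone, reflux, N2
Reagents that add atoms: dimethyl sulfate, COS(=O)(=O)OC
Why: Selective O-alkylation: the 5-hydroxyl is hydrogen-bonded to the C4 carbonyl and is a poor nucleophile, whereas the 8-hydroxyl is an ordinary phenol.

Step 15
Reactants: 25 2-[2,4-bis(benzyloxy)-5-methoxyphenyl]-5-hydroxy-3,7,8-trimethoxy-4H-chromen-4-one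
Product: 26 5,2',4'-trihydroxy-3,7,8,5'-tetramethoxyflavone
Conditions: H2 (1 atm), 10% Pd/C, EtOAc/MeOH, rt
Reagents that add atoms: none
Why: Hydrogenolysis of benzyl aryl ethers on palladium; the tetrasubstituted C2=C3 bond of the chromone, a vinylogous ester, should not be reduced at balloon pressure.

## Compound list

1 | 3,5-dimethoxyphenol | COc1cc(O)cc(OC)c1 | starting material
2 | 3,5-dimethoxyphenyl N-isopropylcarbamate | COc1cc(OC)cc(OC(=O)NC(C)C)c1 | intermediate
3 | 3,5-dimethoxyphenyl N-isopropyl-N-(trimethylsilyl)carbamate | COc1cc(OC)cc(OC(=O)N(C(C)C)[Si](C)(C)C)c1 | intermediate (not isolated)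
4 | 3,5-dimethoxy-2-(trimethylsilyl)phenyl N-isopropyl-N-(trimethylsilyl)carbamate | COc1cc(OC)c([Si](C)(C)C)c(OC(=O)N(C(C)C)[Si](C)(C)C)c1 | intermediate (not isolated)
5 | 3,5-dimethoxy-2-(trimethylsilyl)phenyl N-isopropylcarbamate | COc1cc(OC)c([Si](C)(C)C)c(OC(=O)NC(C)C)c1 | intermediate
6 | 3,5-dimethoxy-2-(trimethylsilyl)phenol (as its amidinium phenoxide) | COc1cc(O)c([Si](C)(C)C)c(OC)c1 | intermediate (not isolated)
7 | 3,5-dimethoxy-2-(trimethylsilyl)phenyl trifluoromethanesulfonate | COc1cc(OC)c([Si](C)(C)C)c(OS(=O)(=O)C(F)(F)F)c1 | intermediate
8 | 3-(benzyloxy)-4-methoxybenzaldehyde | COc1ccc(C=O)cc1OCc1ccccc1 | starting material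
9 | 3-(benzyloxy)-4-methoxyphenyl formate | COc1ccc(OC=O)cc1OCc1ccccc1 | intermediate (not isolated)
10 | 3-(benzyloxy)-4-methoxyphenol | COc1ccc(O)cc1OCc1ccccc1 | intermediate
11 | 2,4-bis(benzyloxy)-1-methoxybenzene | COc1ccc(OCc2ccccc2)cc1OCc1ccccc1 | intermediate
12 | N-{[2,4-bis(benzyloxy)-5-methoxyphenyl]methylidene}-N-methylmethanaminium dichlorophosphate | C[N+](C)=Cc1cc(OC)c(OCc2ccccc2)cc1OCc1ccccc1.[O-]P(Cl)(Cl)=O | intermediate (not isolated)
13 | 2,4-bis(benzyloxy)-5-methoxybenzaldehyde | COc1cc(C=O)c(OCc2ccccc2)cc1OCc1ccccc1 | intermediate
14 | methyl methoxyacetate | COCC(=O)OC | starting material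
15 | methyl 3-[2,4-bis(benzyloxy)-5-methoxyphenyl]-3-hydroxy-2-methoxypropanoate (racemic, both diastereomers) | COC(=O)C(OC)C(O)c1cc(OC)c(OCc2ccccc2)cc1OCc1ccccc1 | intermediate
16 | methyl 3-[2,4-bis(benzyloxy)-5-methoxyphenyl]-2-methoxy-3-oxopropanoate (racemic) | COC(=O)C(OC)C(=O)c1cc(OC)c(OCc2ccccc2)cc1OCc1ccccc1 | intermediate
17 | methyl (Z)-3-[2,4-bis(benzyloxy)-5-methoxyphenyl]-2,3-dimethoxyprop-2-enoate | COC(=O)/C(OC)=C(/OC)c1cc(OC)c(OCc2ccccc2)cc1OCc1ccccc1 | intermediate
18 | (Z)-3-[2,4-bis(benzyloxy)-5-methoxyphenyl]-2,3-dimethoxyprop-2-enoic acid | OC(=O)/C(OC)=C(/OC)c1cc(OC)c(OCc2ccccc2)cc1OCc1ccccc1 | intermediate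
19 | 3,5-dimethoxybenzyne | COC1=CC(OC)=CC#C1 | intermediate (not isolated)
20 | (Z)-3-[2,4-bis(benzyloxy)-5-methoxyphenyl]-1-(2-hydroxy-4,6-dimethoxyphenyl)-2,3-dimethoxyprop-2-en-1-one (as its cesium phenoxide) | COc1cc(O)c(C(=O)/C(OC)=C(/OC)c2cc(OC)c(OCc3ccccc3)cc2OCc2ccccc2)c(OC)c1 | intermediate (not isolated)
21 | 2-[2,4-bis(benzyloxy)-5-methoxyphenyl]-3,5,7-trimethoxy-4H-chromen-4-one | COc1cc(OC)c2c(=O)c(OC)c(-c3cc(OC)c(OCc4ccccc4)cc3OCc3ccccc3)oc2c1 | intermediate
22 | 2-[2,4-bis(benzyloxy)-5-methoxyphenyl]-5-hydroxy-3,7-dimethoxy-4H-chromen-4-one | COc1cc(O)c2c(=O)c(OC)c(-c3cc(OC)c(OCc4ccccc4)cc3OCc3ccccc3)oc2c1 | intermediate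
23 | potassium 2-[2,4-bis(benzyloxy)-5-methoxyphenyl]-5-hydroxy-3,7-dimethoxy-4-oxo-4H-chromen-8-yl sulfate | COc1cc(O)c2c(=O)c(OC)c(-c3cc(OC)c(OCc4ccccc4)cc3OCc3ccccc3)oc2c1OS(=O)(=O)[O-].[K+] | intermediate (not isolated)
24 | 2-[2,4-bis(benzyloxy)-5-methoxyphenyl]-5,8-dihydroxy-3,7-dimethoxy-4H-chromen-4-one | COc1cc(O)c2c(=O)c(OC)c(-c3cc(OC)c(OCc4ccccc4)cc3OCc3ccccc3)oc2c1O | intermediate
25 | 2-[2,4-bis(benzyloxy)-5-methoxyphenyl]-5-hydroxy-3,7,8-trimethoxy-4H-chromen-4-one | COc1cc(O)c2c(=O)c(OC)c(-c3cc(OC)c(OCc4ccccc4)cc3OCc3ccccc3)oc2c1OC | intermediate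
26 | 5,2',4'-trihydroxy-3,7,8,5'-tetramethoxyflavone | COc1cc(-c2oc3c(OC)c(OC)cc(O)c3c(=O)c2OC)c(O)cc1O | target

## Step count and risks

Total: 15 steps. Longest linear sequence: 12 steps (steps 4–15 from **8**); the ring A branch (steps 1–3) joins at step 11.

**Step 11 (key step).** The most likely failure is protonation of the aryl anion before the acyl group has migrated, which would end in simple O‑arylation of the acid. Migration onto the crowded, donor‑substituted acyl carbon may also be slow, and the ring closure may stop at the stage of **20**. The fallback separates insertion from construction of ring C. It sets out from **7** and **13** and returns at **21**.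
- Silyl triflate **7** would be treated with methoxyacetic acid and CsF in THF at 125 °C. An unhindered aliphatic acid is the best‑behaved partner for this insertion and should give 1‑(2‑hydroxy‑4,6‑dimethoxyphenyl)‑2‑methoxyethan‑1‑one F1.
- Aldehyde **13** would be oxidised with NaClO2 and NaH2PO4 in the presence of 2‑methyl‑2‑butene to 2,4‑bis(benzyloxy)‑5‑methoxybenzoic acid F2.
- Carbodiimide esterification of the two would give 3,5‑dimethoxy‑2‑(methoxyacetyl)phenyl 2,4‑bis(benzyloxy)‑5‑methoxybenzoate F3.
- Baker–Venkataraman rearrangement with KOH in pyridine would give 1‑[2,4‑bis(benzyloxy)‑5‑methoxyphenyl]‑3‑(2‑hydroxy‑4,6‑dimethoxyphenyl)‑2‑methoxypropane‑1,3‑dione F4.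
- Cyclodehydration with catalytic toluenesulfonic acid in warm toluene would give **21**.

**Step 13.** Conversion in the persulfate oxidation may be low because the chelated, lipophilic phenol dissolves and ionises poorly in aqueous alkali, and the hydroquinone product may be oxidised further to the quinone. The fallback introduces the C8 oxygen by halogenation and copper‑mediated substitution. It sets out from **21** and returns at **25**.
- Bromination of **21** with N‑bromosuccinimide in DMF at 0 °C should go to C8, the usual position for 5,7‑dimethoxyflavones, giving 2‑[2,4‑bis(benzyloxy)‑5‑methoxyphenyl]‑8‑bromo‑3,5,7‑trimethoxy‑4H‑chromen‑4‑one F5. Competing bromination at C6 or on the electron‑rich ring B would have to be checked.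
- Methoxide exchange with NaOMe and CuBr in DMF/MeOH at 110 °C would give 2‑[2,4‑bis(benzyloxy)‑5‑methoxyphenyl]‑3,5,7,8‑tetramethoxy‑4H‑chromen‑4‑one F6.
- Chelation‑controlled demethylation as in step 12 (AlCl3, MeCN) would then give **25**.

**Step 9.** Methylation may occur partly on carbon and give the quaternary α‑methyl ketoester. The fallback forms the enol C–O bond by vinylic substitution, not by alkylation. It sets out from **16** and returns at **17**.
- O‑Sulfonylation of **16** with toluenesulfonyl chloride, N‑methylimidazole and Et3N is reliably oxygen‑selective and should give methyl (Z)‑3‑[2,4‑bis(benzyloxy)‑5‑methoxyphenyl]‑2‑methoxy‑3‑(tosyloxy)prop‑2‑enoate F7.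
- Addition–elimination with NaOMe in MeOH/THF at 0 °C would give **17**.

**Step 12.** Selectivity may be lost through competing cleavage of the benzyl ethers or of the 3‑methoxyl. The fallback accepts the loss of the benzyl groups and restores them. It sets out from **21** and returns at **22**.
- BCl3 in CH2Cl2 at −78 → 0 °C would remove the 5‑methyl group and both benzyl groups, giving 2‑(2,4‑dihydroxy‑5‑methoxyphenyl)‑5‑hydroxy‑3,7‑dimethoxy‑4H‑chromen‑4‑one F8.
- Benzylation with two equivalents of BnBr and K2CO3 in acetone would then take place only on the two ring B hydroxyls and give **22**, because the chelated 5‑hydroxyl is inert under these conditions.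

## Further compounds

F1 | step 11 | 1-(2-hydroxy-4,6-dimethoxyphenyl)-2-methoxyethan-1-one | COCC(=O)c1c(O)cc(OC)cc1OC
F2 | step 11 | 2,4-bis(benzyloxy)-5-methoxybenzoic acid | COc1cc(C(=O)O)c(OCc2ccccc2)cc1OCc1ccccc1
F3 | step 11 | 3,5-dimethoxy-2-(methoxyacetyl)phenyl 2,4-bis(benzyloxy)-5-methoxybenzoate | COCC(=O)c1c(OC)cc(OC)cc1OC(=O)c1cc(OC)c(OCc2ccccc2)cc1OCc1ccccc1
F4 | step 11 | 1-[2,4-bis(benzyloxy)-5-methoxyphenyl]-3-(2-hydroxy-4,6-dimethoxyphenyl)-2-methoxypropane-1,3-dione (racemic, enolisable) | COc1cc(O)c(C(=O)C(OC)C(=O)c2cc(OC)c(OCc3ccccc3)cc2OCc2ccccc2)c(OC)c1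
F5 | step 13 | 2-[2,4-bis(benzyloxy)-5-methoxyphenyl]-8-bromo-3,5,7-trimethoxy-4H-chromen-4-one | COc1cc(OC)c2c(=O)c(OC)c(-c3cc(OC)c(OCc4ccccc4)cc3OCc3ccccc3)oc2c1Br
F6 | step 13 | 2-[2,4-bis(benzyloxy)-5-methoxyphenyl]-3,5,7,8-tetramethoxy-4H-chromen-4-one | COc1cc(OC)c2c(=O)c(OC)c(-c3cc(OC)c(OCc4ccccc4)cc3OCc3ccccc3)oc2c1OC
F7 | step 9 | methyl (Z)-3-[2,4-bis(benzyloxy)-5-methoxyphenyl]-2-methoxy-3-(tosyloxy)prop-2-enoate | COC(=O)/C(OC)=C(/OS(=O)(=O)c1ccc(C)cc1)c1cc(OC)c(OCc2ccccc2)cc1OCc1ccccc1
F8 | step 12 | 2-(2,4-dihydroxy-5-methoxyphenyl)-5-hydroxy-3,7-dimethoxy-4H-chromen-4-one | COc1cc(O)c2c(=O)c(OC)c(-c3cc(OC)c(O)cc3O)oc2c1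
A1 | alternative 1 | 1-[6-(benzyloxy)-3,4-dimethoxy-2-(methoxymethoxy)phenyl]-3-[2,4-bis(benzyloxy)-5-methoxyphenyl]-2-methoxypropane-1,3-dione (racemic, enolisable) | COCOc1c(C(=O)C(OC)C(=O)c2cc(OC)c(OCc3ccccc3)cc2OCc2ccccc2)c(OCc2ccccc2)cc(OC)c1OC
A2 | alternative 1 | 1-(benzyloxy)-2-iodo-4,5-dimethoxy-3-(methoxymethoxy)benzene | COCOc1c(I)c(OCc2ccccc2)cc(OC)c1OC
A3 | alternative 1 | 1-[2,4-bis(benzyloxy)-5-methoxyphenyl]-2-methoxyethan-1-one | COCC(=O)c1cc(OC)c(OCc2ccccc2)cc1OCc1ccccc1
A4 | alternative 2 | 2-(2,4-dihydroxy-5-methoxyphenyl)-3,5,7,8-tetramethoxy-4H-chromen-4-one | COc1cc(-c2oc3c(OC)c(OC)cc(OC)c3c(=O)c2OC)c(O)cc1O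
A5 | alternative 2 | 2-ethynyl-3,5,7,8-tetramethoxy-4H-chromen-4-one | C#Cc1oc2c(OC)c(OC)cc(OC)c2c(=O)c1OC
A6 | alternative 2 | 1,4-dimethoxy-1,3-bis(trimethylsilyloxy)buta-1,3-diene (mixture of geometric isomers) | COC=C(O[Si](C)(C)C)C=C(OC)O[Si](C)(C)C
A7 | alternative 3 | racemic trans-5-(benzyloxy)-2-[2,4-bis(benzyloxy)-5-methoxyphenyl]-3-hydroxy-7,8-dimethoxychroman-4-one (2R,3R enantiomer drawn) | COc1cc([C@H]2Oc3c(OC)c(OC)cc(OCc4ccccc4)c3C(=O)[C@@H]2O)c(OCc2ccccc2)cc1OCc1ccccc1
A8 | alternative 3 | 6-(benzyloxy)-2-{1-[2,4-bis(benzyloxy)-5-methoxyphenyl]-2-oxoethoxy}-3,4-dimethoxybenzaldehyde (racemic) | O=CC(Oc1c(C=O)c(OCc2ccccc2)cc(OC)c1OC)c1cc(OC)c(OCc2ccccc2)cc1OCc1ccccc1
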